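## Retrosynthetic overview

- Target 19 comes from double O-methylation of diol 17, which comes from LiAlH4 opening of the trans-fused aryltetralin lactone 16.
- 16 comes from carbinol 15 by cationic Friedel–Crafts closure of the C1–C8a bond, which forms the tetralin carbocycle and sets C1.
- 15 comes from an intermolecular lithium-enolate aldol of (S)-β-veratryl-γ-butyrolactone 12 with veratraldehyde 13, which forms the C1–C2 bond, joins the two aryl halves and sets C2.
- 12 comes from Evans alkylation of imide 4 (acid 1 plus auxiliary 2) with tert-butyl bromoacetate 5, which sets C3, followed by auxiliary removal, acid reduction and lactonisation.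
- Ring order: the γ-lactone first, then the tetralin carbocycle; the lactone is opened at the end.

Assumption: the SMILES is read as (1R,2S,3S), the 1,2-trans-2,3-trans tetralin; NaN(SiMe3)2, LiN(SiMe3)2 and BH3·THF are used as purchased solutions.

## Route

Step 1
Reactants: 1 3-(3,4-dimethoxyphenyl)propanoic acid; 2 (R)-4-benzyl-2-oxazolidinone
Product: 4 (4R)-4-benzyl-3-[3-(3,4-dimethoxyphenyl)propanoyl]oxazolidin-2-one, via mixed pivalic anhydride 3 (not isolated)
Conditions: PivCl, Et3N, THF, −20 °C; then LiCl, 2, −20 °C → rt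
Reagents that add atoms: none
Why: N-acylation of the oxazolidinone through the mixed pivalic anhydride (LiCl/Et3N activation) is a standard imide formation in which the hindered pivaloyl carbonyl steers attack to the desired acyl group; no stereocentre is formed.

Step 2
Reactants: 4 (4R)-4-benzyl-3-[3-(3,4-dimethoxyphenyl)propanoyl]oxazolidin-2-one; 5 tert-butyl bromoacetate
Product: 7 tert-butyl (3S)-4-[(4R)-4-benzyl-2-oxooxazolidin-3-yl]-3-(3,4-dimethoxybenzyl)-4-oxobutanoate, via sodium Z-enolate 6 (not isolated)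
Conditions: NaN(SiMe3)2 (1.1 equiv), THF, −78 °C; then 5, −78 → −40 °C; aq. NH4Cl
Reagents that add atoms: none
Why: Evans asymmetric alkylation, in which the chelated sodium Z-enolate is attacked by the reactive bromoacetate on the face opposite the benzyl group of the (R)-auxiliary, setting the new centre as 3S (future C3 of the target) with high diastereoselectivity.

Step 3
Reactants: 7 tert-butyl (3S)-4-[(4R)-4-benzyl-2-oxooxazolidin-3-yl]-3-(3,4-dimethoxybenzyl)-4-oxobutanoate
Product: 9 (2S)-4-tert-butoxy-2-(3,4-dimethoxybenzyl)-4-oxobutanoic acid, via lithium peroxycarboxylate 8 (not isolated)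
Conditions: LiOH·H2O, 30% H2O2, THF/H2O (3:1), 0 °C; then aq. Na2SO3; 1 M HCl to pH 3, 0 °C
Reagents that add atoms: hydrogen peroxide, OO
Why: Hydroperoxide-mediated imide hydrolysis, in which LiOOH attacks the exocyclic imide carbonyl selectively and releases the recoverable auxiliary without touching the tert-butyl ester or epimerising the α-centre, after which sulfite reduces the peracid salt to the acid.

Step 4
Reactants: 9 (2S)-4-tert-butoxy-2-(3,4-dimethoxybenzyl)-4-oxobutanoic acid
Product: 10 tert-butyl (3S)-3-(3,4-dimethoxybenzyl)-4-hydroxybutanoate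
Conditions: BH3·THF (1.5 equiv), THF, 0 °C → rt; then H2O, 0 °C
Reagents that add atoms: none
Why: Chemoselective borane reduction of a carboxylic acid (via the acyloxyborane) in the presence of a tert-butyl ester and aryl ethers; the stereocentre is not involved.

Step 5
Reactants: 10 tert-butyl (3S)-3-(3,4-dimethoxybenzyl)-4-hydroxybutanoate
Product: 12 (4S)-4-(3,4-dimethoxybenzyl)dihydrofuran-2(3H)-one, via hydroxy acid 11 (not isolated)
Conditions: p-TsOH·H2O (10 mol %), toluene, 80 °C
Reagents that add atoms: none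
Why: Acid-catalysed tert-butyl ester cleavage (loss of isobutene) followed by spontaneous γ-lactonisation of the hydroxy acid, a five-membered ring closure that leaves the stereocentre untouched.

Step 6
Reactants: 12 (4S)-4-(3,4-dimethoxybenzyl)dihydrofuran-2(3H)-one; 13 3,4-dimethoxybenzaldehyde
Product: 15 (3R,4S)-4-(3,4-dimethoxybenzyl)-3-[(3,4-dimethoxyphenyl)(hydroxy)methyl]dihydrofuran-2(3H)-one as a mixture of carbinol epimers, via lithium lactone enolate 14 (not isolated)
Conditions: LiN(SiMe3)2 (1.1 equiv), THF, −78 °C; then 13, −78 °C, 1 h; AcOH quench at −78 °C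
Reagents that add atoms: none
Why: Intermolecular lithium-enolate aldol addition, in which the aldehyde approaches the enolate anti to the C4 benzyl group and so fixes the 3,4-trans relationship (3R, future C2 of the target), while the carbinol centre forms as an inconsequential epimer mixture because it is ionised in step 7.

Step 7
Reactants: 15 (3R,4S)-4-(3,4-dimethoxybenzyl)-3-[(3,4-dimethoxyphenyl)(hydroxy)methyl]dihydrofuran-2(3H)-one
Product: 16 (3aS,9R,9aS)-9-(3,4-dimethoxyphenyl)-6,7-dimethoxy-3a,4,9,9a-tetrahydronaphtho[2,3-c]furan-1(3H)-one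
Conditions: TFA, CH2Cl2, 0 °C → rt
Reagents that add atoms: none
Why: Intramolecular Friedel–Crafts alkylation, in which both carbinol epimers ionise to the same p-methoxy-stabilised benzylic cation that is captured para to a methoxy group of the benzyl ring through a chair-like transition state with the aryl group pseudo-equatorial, giving the 1,2-trans-2,3-trans tetralin (9R, future C1).

Step 8
Reactants: 16 (3aS,9R,9aS)-9-(3,4-dimethoxyphenyl)-6,7-dimethoxy-3a,4,9,9a-tetrahydronaphtho[2,3-c]furan-1(3H)-one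
Product: 17 [(1R,2S,3S)-1-(3,4-dimethoxyphenyl)-6,7-dimethoxy-1,2,3,4-tetrahydronaphthalene-2,3-diyl]dimethanol
Conditions: LiAlH4, THF, 0 °C → rt; H2O quench
Reagents that add atoms: none
Why: Hydride reduction of the lactone to the 1,4-diol is fast, removes the epimerisable α-carbonyl position before it can equilibrate, and leaves the aryl methyl ethers and all three stereocentres intact.

Step 9
Reactants: 17 [(1R,2S,3S)-1-(3,4-dimethoxyphenyl)-6,7-dimethoxy-1,2,3,4-tetrahydronaphthalene-2,3-diyl]dimethanol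
Product: 19 phyltetralin, via disodium dialkoxide 18 (not isolated)
Conditions: NaH (3 equiv), THF/DMF, 0 °C; then MeI (4 equiv), 0 °C → rt
Reagents that add atoms: iodomethane, CI
Why: Double Williamson ether synthesis on two unhindered primary alkoxides; no stereocentre is touched and no other acidic or electrophilic site is present.

## Compound list

1 | 3-(3,4-dimethoxyphenyl)propanoic acid | COc1ccc(CCC(=O)O)cc1OC | starting material
2 | (R)-4-benzyl-2-oxazolidinone | O=C1N[C@H](Cc2ccccc2)CO1 | starting material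
3 | 3-(3,4-dimethoxyphenyl)propanoic pivalic anhydride (not isolated) | COc1ccc(CCC(=O)OC(=O)C(C)(C)C)cc1OC | intermediate
4 | (4R)-4-benzyl-3-[3-(3,4-dimethoxyphenyl)propanoyl]oxazolidin-2-one | COc1ccc(CCC(=O)N2[C@H](Cc3ccccc3)COC2=O)cc1OC | intermediate
5 | tert-butyl bromoacetate | CC(C)(C)OC(=O)CBr | starting material
6 | sodium (Z)-enolate of 4 (not isolated) | COc1ccc(C/C=C(\[O-])N2[C@H](Cc3ccccc3)COC2=O)cc1OC.[Na+] | intermediate
7 | tert-butyl (3S)-4-[(4R)-4-benzyl-2-oxooxazolidin-3-yl]-3-(3,4-dimethoxybenzyl)-4-oxobutanoate | COc1ccc(C[C@@H](CC(=O)OC(C)(C)C)C(=O)N2[C@H](Cc3ccccc3)COC2=O)cc1OC | intermediate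
8 | lithium (2S)-4-tert-butoxy-2-(3,4-dimethoxybenzyl)-4-oxobutaneperoxoate (not isolated) | COc1ccc(C[C@@H](CC(=O)OC(C)(C)C)C(=O)O[O-])cc1OC.[Li+] | intermediate
9 | (2S)-4-tert-butoxy-2-(3,4-dimethoxybenzyl)-4-oxobutanoic acid | COc1ccc(C[C@@H](CC(=O)OC(C)(C)C)C(=O)O)cc1OC | intermediate
10 | tert-butyl (3S)-3-(3,4-dimethoxybenzyl)-4-hydroxybutanoate | COc1ccc(C[C@@H](CC(=O)OC(C)(C)C)CO)cc1OC | intermediate
11 | (3S)-3-(3,4-dimethoxybenzyl)-4-hydroxybutanoic acid (not isolated) | COc1ccc(C[C@@H](CC(=O)O)CO)cc1OC | intermediate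
12 | (4S)-4-(3,4-dimethoxybenzyl)dihydrofuran-2(3H)-one | COc1ccc(C[C@H]2CC(=O)OC2)cc1OC | intermediate
13 | 3,4-dimethoxybenzaldehyde (veratraldehyde) | COc1ccc(C=O)cc1OC | starting material
14 | lithium enolate of 12 (not isolated) | COc1ccc(C[C@H]2C=C([O-])OC2)cc1OC.[Li+] | intermediate
15 | (3R,4S)-4-(3,4-dimethoxybenzyl)-3-[(3,4-dimethoxyphenyl)(hydroxy)methyl]dihydrofuran-2(3H)-one (carbinol centre: both epimers) | O=C1OC[C@@H](Cc2ccc(OC)c(OC)c2)[C@@H]1C(O)c1ccc(OC)c(OC)c1 | intermediate
16 | (3aS,9R,9aS)-9-(3,4-dimethoxyphenyl)-6,7-dimethoxy-3a,4,9,9a-tetrahydronaphtho[2,3-c]furan-1(3H)-one | O=C1OC[C@H]2Cc3cc(OC)c(OC)cc3[C@@H](c3ccc(OC)c(OC)c3)[C@H]12 | intermediate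
17 | [(1R,2S,3S)-1-(3,4-dimethoxyphenyl)-6,7-dimethoxy-1,2,3,4-tetrahydronaphthalene-2,3-diyl]dimethanol | OC[C@H]1Cc2cc(OC)c(OC)cc2[C@@H](c2ccc(OC)c(OC)c2)[C@@H]1CO | intermediate
18 | disodium dialkoxide of 17 (not isolated) | [O-]C[C@H]1Cc2cc(OC)c(OC)cc2[C@@H](c2ccc(OC)c(OC)c2)[C@@H]1C[O-].[Na+].[Na+] | intermediate
19 | phyltetralin, (1R,2S,3S)-1-(3,4-dimethoxyphenyl)-6,7-dimethoxy-2,3-bis(methoxymethyl)-1,2,3,4-tetrahydronaphthalene | COC[C@H]1Cc2cc(OC)c(OC)cc2[C@@H](c2ccc(OC)c(OC)c2)[C@@H]1COC | target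

## Step count and risks

Total steps: 9. Longest linear sequence: 9 steps (1 → 19); compounds 2, 5 and 13 are purchased.

The three steps most likely to fail:

**Step 2 (Evans alkylation with the bromoacetate: incomplete conversion or eroded dr).** The fallback sets out from 4 and returns at 12. Imide 4 is alkylated instead with allyl bromide (NaN(SiMe3)2, THF, −78 °C), the most dependable Evans electrophile, to give (4R)-4-benzyl-3-[(2R)-2-(3,4-dimethoxybenzyl)pent-4-enoyl]oxazolidin-2-one F1, which has the same spatial arrangement as 7. The auxiliary is removed reductively with LiBH4 in THF/MeOH at 0 °C to give (2R)-2-(3,4-dimethoxybenzyl)pent-4-en-1-ol F2. Oxidative cleavage of the alkene (catalytic OsO4, NaIO4, 2,6-lutidine, dioxane/H2O) gives the hydroxy aldehyde, which closes to (4S)-4-(3,4-dimethoxybenzyl)tetrahydrofuran-2-ol F3. Oxidation of the lactol with catalytic TEMPO and PhI(OAc)2 in CH2Cl2 delivers lactone 12.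

**Step 6 (aldol: retro-aldol on work-up or poor conversion).** The fallback sets out from 12 and returns at 15. The lithium enolate of 12 (2.2 equiv LiN(SiMe3)2, THF, −78 °C) is C-acylated in a Claisen-type condensation with 3,4-dimethoxybenzoyl chloride to give (3R,4S)-3-(3,4-dimethoxybenzoyl)-4-(3,4-dimethoxybenzyl)dihydrofuran-2(3H)-one F4. The β-keto lactone settles in the trans arrangement. Reduction of the ketone with NaBH4 in MeOH at 0 °C gives carbinol 15 as an epimer mixture, which is equally suitable for step 7.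

**Step 7 (Friedel–Crafts closure onto the lactone: elimination to the benzylidene lactone or imperfect stereocontrol).** The fallback sets out from 15 and returns at 17. The lactone is reduced first (LiAlH4, THF, 0 °C) to (2S,3S)-2-(3,4-dimethoxybenzyl)-3-[(3,4-dimethoxyphenyl)(hydroxy)methyl]butane-1,4-diol F5. The strain-free open-chain triol is then cyclised with TFA in CH2Cl2 at 0 °C, followed by K2CO3/MeOH to cleave any trifluoroacetate esters. Any benzylic tetrahydrofuran ether formed by O-capture re-ionises under the acid, and the irreversible C–C closure gives the all-equatorial trans,trans diol 17.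

## Further compounds

F1 | step 2 | (4R)-4-benzyl-3-[(2R)-2-(3,4-dimethoxybenzyl)pent-4-enoyl]oxazolidin-2-one | COc1ccc(C[C@@H](CC=C)C(=O)N2[C@H](Cc3ccccc3)COC2=O)cc1OC
F2 | step 2 | (2R)-2-(3,4-dimethoxybenzyl)pent-4-en-1-ol | COc1ccc(C[C@@H](CC=C)CO)cc1OC
F3 | step 2 | (4S)-4-(3,4-dimethoxybenzyl)tetrahydrofuran-2-ol (anomer mixture) | COc1ccc(C[C@H]2CC(O)OC2)cc1OC
F4 | step 6 | (3R,4S)-3-(3,4-dimethoxybenzoyl)-4-(3,4-dimethoxybenzyl)dihydrofuran-2(3H)-one | O=C1OC[C@@H](Cc2ccc(OC)c(OC)c2)[C@@H]1C(=O)c1ccc(OC)c(OC)c1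
F5 | step 7 | (2S,3S)-2-(3,4-dimethoxybenzyl)-3-[(3,4-dimethoxyphenyl)(hydroxy)methyl]butane-1,4-diol (carbinol centre: both epimers) | OC[C@@H](Cc1ccc(OC)c(OC)c1)[C@@H](CO)C(O)c1ccc(OC)c(OC)c1
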